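Subtract the impurity from the catalyst before reading any clock on elm, the flask asked about. I assume each impurity takes one free catalyst for good. The impurity, charged at less than the catalyst, is then the limiting reagent of that loss, and what keeps turning over is the working catalyst, charge minus impurity, 22.2 µM, or 69.4% of the charge.

| setting | elm | alder | flask |
|---|---|---|---|
| left-handed substrate | 40 mM | 27 mM | 40 mM |
| right-handed substrate | 40 mM | 27 mM | 40 mM |
| coupling partner | 88 mM | 88 mM | 88.0 mM |
| free catalyst | 32 µM | 32 µM | 32 µM |
| impurity | 9.8 µM | 9.8 µM | 9.8 µM |
| remark | the very flask that is asked about, followed so far | run made earlier |  |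
| time |  |  | 10 min |

elm run (percent of the left-handed substrate and right-handed substrate together charged)

| time / s | left-handed product / % | left-handed substrate / % |
|---|---|---|
| 10.0 | 7.6 | 42.9 |
| 20.0 | 12.1 | 35.8 |
| 30.0 | 17.2 | 32.2 |
| 60.0 | 26.2 | 25.2 |
| 120 | 37.3 | 14.8 |

alder run (percent of the left-handed substrate and right-handed substrate together charged)

| time / min | left-handed product / % | left-handed substrate / % |
|---|---|---|
| 1.33 | 31.3 | 17.5 |
| 3.00 | 45.6 | 7.1 |
| 4.00 | 47.2 | 5.5 |
| 6.00 | 49.9 | 2.7 |
| 8.00 | 51.5 | 2.0 |

(readings scatter by 1 percentage point)

- concentration of left-handed product at 10 min, in mM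
- concentration of left-handed substrate at 10 min, in mM
- concentration of coupling partner at 10 min, in mM

- free catalyst is single-handed; left-handed substrate and right-handed substrate are mirror images of each other, charged as a racemate, each of them at the stated concentration

My ladder has this loss on its first rung, assumed over before elm's first reading at 10.0 s. Next comes left-handed substrate: its fall to 32.2% at 30.0 s reads as 0.0147 /s, a half-life near 0.788 min, short against 10 min. Slowest is the creep of left-handed substrate plus product in alder, 3.5 percentage points above its starting share by 8.00 min, which I read as racemisation. Alder has elm's working catalyst, but it has less substrate on the same coupling partner and its last reading comes earlier than 10 min, so that reading doesn't give elm's state. I use its shares as a rough estimate for elm at 10 min: left-handed product near 41.2 mM and left-handed substrate near 1.60 mM. For coupling partner I commit to less than 46.8 mM, by whatever right-handed product takes, which no reading shows.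

The forecast gives 41.2 mM, 2.4 mM and 46.8 mM, on the ground “Assuming 1:1 consumption”.

The flask gives 41.1 mM of left-handed product, 2.17 mM of left-handed substrate and 19.4 mM of coupling partner.

    2 coupling partner → homo dimer (k = 0.00334 /M/s)
    coupling partner + free catalyst + left-handed substrate → free catalyst + left-handed product (k = 7900 /M²/s)
    coupling partner + free catalyst + right-handed substrate → free catalyst + right-handed product (k = 1780 /M²/s)
    free catalyst + impurity → spent catalyst (k = 18200 /M/s)
    left-handed substrate ⇌ right-handed substrate (k = 3.52 × 10⁻⁴ /s)

In the flask, impurity stands at 0% and free catalyst at 69.4%, against my 69.4%. The neighbouring flask has 13.0 µM of catalyst, so its working catalyst is 3.20 µM, or 24.6% of its charge, and it holds 24.6% free catalyst. Scaled by working catalyst, its 10.0 min equal 1.44 min of the flask's time. The flask at 1.00 min has 23.7% left-handed substrate and 26.6% left-handed product. The neighbour at 10.0 min has 21.6% and 31.1%, which is 17.2 mM of left-handed substrate.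

(All runs are calculated from invented constants; the scatter is artificial.)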